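**Retrosynthetic overview** (germacrane numbering: C1 ketone, C4/C5 oxirane, C6 lactone CH–O, C7=C11 butenolide alkene, C8 CH–O-tigloyl, C10=C14 exo-methylene, C12 lactone C=O, C13 CH2OAc, C15 methyl)
1. Ten-membered carbocycle (last ring): C1–C10 bond by coupling the acyl radical of a C1 aldehyde with the C10 alkenyl bromide on nickel; the enone arrives at its final oxidation level and no stereocentre is made.
2. C8–C9 and C8 (S): catalytic asymmetric 2-bromoallylation of a butenolide-4-carbaldehyde with 2,3-dibromopropene, then tigloylation.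
3. Butenolide (second ring, C7/C11–C13): vinylcuprate addition to a γ-hydroxy ynoate, formaldehyde trapping, lactonisation, acetylation; the vinyl group is then cut to the C8 aldehyde.
4. Oxirane (first ring, C4/C5): hydroxyl-directed threo epoxidation from the C6 carbinol, itself set by asymmetric propiolate addition to an (E)-enal.
5. (E)-C4=C5 alkene: Negishi carboalumination/hydroxymethylation of O-silyl pent-4-yn-1-ol.

Assumption: the TBS ether of pent-4-yn-1-ol is bought as such, and for the two ligand-controlled steps (3 and 7) the ligand enantiomer is the one that gives the stated configuration (both antipodes are available).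

**Step 1**
Reactants: 1 tert-butyl(dimethyl)(pent-4-yn-1-yloxy)silane
Product: 3 (2E)-6-{[tert-butyl(dimethyl)silyl]oxy}-3-methylhex-2-en-1-ol, via alkenyl(dimethyl)alane 2 (not isolated)
Conditions: AlMe3 (2 equiv), Cp2ZrCl2 (0.25 equiv), CH2Cl2, 0 °C → rt; then (CH2O)n, THF, 0 °C → rt; aq. KNaC4H4O6
Reagents that add atoms: trimethylaluminium, C[Al](C)C; formaldehyde (as paraformaldehyde), C=O
Why: Negishi zirconium-catalysed carboalumination adds methyl and aluminium syn across the terminal alkyne (methyl to the internal carbon) and the alkenylalane is hydroxymethylated with retention, which fixes the E trisubstituted C4=C5 alkene.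

**Step 2**
Reactants: 3 (2E)-6-{[tert-butyl(dimethyl)silyl]oxy}-3-methylhex-2-en-1-ol
Product: 4 (2E)-6-{[tert-butyl(dimethyl)silyl]oxy}-3-methylhex-2-enal
Conditions: MnO2 (15 equiv), CH2Cl2, rt
Reagents that add atoms: none
Why: Chemoselective MnO2 oxidation of the allylic alcohol; no stereocentre is involved and the E geometry is kept.

**Step 3**
Reactants: 4 (2E)-6-{[tert-butyl(dimethyl)silyl]oxy}-3-methylhex-2-enal; 5 methyl propiolate
Product: 7 methyl (4R,5E)-9-{[tert-butyl(dimethyl)silyl]oxy}-4-hydroxy-6-methylnon-5-en-2-ynoate, via methylzinc acetylide 6 (not isolated)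
Conditions: 5 (3 equiv), ZnMe2 (3 equiv), ProPhenol ligand (10 mol %, enantiomer giving 4R), Ph3P=O (20 mol %), toluene, 4 °C
Reagents that add atoms: none
Why: Trost ProPhenol/zinc asymmetric alkynylation of an enal, in which the dinuclear zinc catalyst delivers the zinc acetylide to one aldehyde face and so sets C6 (4R in 7) by catalyst control.

**Step 4**
Reactants: 7 methyl (4R,5E)-9-{[tert-butyl(dimethyl)silyl]oxy}-4-hydroxy-6-methylnon-5-en-2-ynoate
Product: 8 methyl (4S)-4-hydroxy-4-[(2R,3R)-3-(3-{[tert-butyl(dimethyl)silyl]oxy}propyl)-3-methyloxiran-2-yl]but-2-ynoate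
Conditions: mCPBA (1.3 equiv), NaHCO3, CH2Cl2, 0 °C
Reagents that add atoms: 3-chloroperoxybenzoic acid, OOC(=O)c1cccc(Cl)c1
Why: Hydroxyl-directed (Henbest-type) peracid epoxidation of an acyclic secondary allylic alcohol: A(1,3) strain with the methyl cis to the carbinol puts the carbinol C–H in the alkene plane and the hydrogen-bonded peracid attacks syn to OH, giving the threo epoxy alcohol (C4 R, C5 R from C6), while the electron-poor ynoate is untouched.

**Step 5**
Reactants: 8 methyl (4S)-4-hydroxy-4-[(2R,3R)-3-(3-{[tert-butyl(dimethyl)silyl]oxy}propyl)-3-methyloxiran-2-yl]but-2-ynoate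
Product: 12 {(5S)-5-[(2R,3R)-3-(3-{[tert-butyl(dimethyl)silyl]oxy}propyl)-3-methyloxiran-2-yl]-4-ethenyl-2-oxo-2,5-dihydrofuran-3-yl}methyl acetate, via alkenyl(vinyl)cuprate 9 (not isolated), via (2Z)-dihydroxy dienoate 10 (not isolated), via hydroxymethyl butenolide 11 (not isolated)
Conditions: CH2=CHMgBr (4.4 equiv), CuBr·SMe2 (2.2 equiv), THF, −78 °C; HCHO (g), −78 → −40 °C; AcOH, −78 °C, cold aq. NH4Cl; crude, PPTS (cat.), CH2Cl2, rt; then Ac2O, pyridine, DMAP (cat.), 0 °C
Reagents that add atoms: vinylmagnesium bromide, C=C[Mg]Br; formaldehyde, C=O; acetic anhydride, CC(=O)OC(C)=O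
Why: Tandem conjugate addition–aldol–lactonisation: syn carbocupration of the ynoate puts vinyl on C7, the α-cuprio enoate is hydroxymethylated by formaldehyde on the side of the small vinyl group, and the resulting (Z)-γ-hydroxy ester lactonises under acid before the only remaining hydroxyl is acetylated, so C6 is never exposed to base once the lactone exists.

**Step 6**
Reactants: 12 {(5S)-5-[(2R,3R)-3-(3-{[tert-butyl(dimethyl)silyl]oxy}propyl)-3-methyloxiran-2-yl]-4-ethenyl-2-oxo-2,5-dihydrofuran-3-yl}methyl acetate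
Product: 14 {(5S)-5-[(2R,3R)-3-(3-{[tert-butyl(dimethyl)silyl]oxy}propyl)-3-methyloxiran-2-yl]-4-formyl-2-oxo-2,5-dihydrofuran-3-yl}methyl acetate, via secondary ozonide 13 (not isolated)
Conditions: O3, CH2Cl2, −78 °C (Sudan Red 7B end point); Me2S, −78 °C → rt
Reagents that add atoms: ozone, [O-][O+]=O
Why: Ozonolysis with reductive work-up cleaves the terminal vinyl group, the only alkene left that is not both tetrasubstituted and ester-conjugated, under neutral conditions that spare the base-sensitive C6–H and the epoxide.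

**Step 7**
Reactants: 14 {(5S)-5-[(2R,3R)-3-(3-{[tert-butyl(dimethyl)silyl]oxy}propyl)-3-methyloxiran-2-yl]-4-formyl-2-oxo-2,5-dihydrofuran-3-yl}methyl acetate; 15 2,3-dibromopropene
Product: 16 {(5S)-4-[(1S)-3-bromo-1-hydroxybut-3-en-1-yl]-5-[(2R,3R)-3-(3-{[tert-butyl(dimethyl)silyl]oxy}propyl)-3-methyloxiran-2-yl]-2-oxo-2,5-dihydrofuran-3-yl}methyl acetate
Conditions: 15 (2 equiv), CrCl2 (15 mol %), Kishi oxazoline–sulfonamide ligand (17 mol %, enantiomer giving 8S), Et3N (17 mol %), cobalt phthalocyanine Co(C32H16N8) (2 mol %), Mn powder, Cp2ZrCl2, LiCl, MeCN, rt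
Reagents that add atoms: none
Why: Kishi's catalytic asymmetric cobalt/chromium 2-haloallylation (Nozaki–Hiyama–Kishi type): cobalt activates only the allylic C–Br bond, the vinylic C–Br bond survives because no nickel is present, and the ligand-bound allylchromium adds through a closed transition state to one aldehyde face, setting C8 (S) by catalyst control.

**Step 8**
Reactants: 16 {(5S)-4-[(1S)-3-bromo-1-hydroxybut-3-en-1-yl]-5-[(2R,3R)-3-(3-{[tert-butyl(dimethyl)silyl]oxy}propyl)-3-methyloxiran-2-yl]-2-oxo-2,5-dihydrofuran-3-yl}methyl acetate; 17 (2E)-2-methylbut-2-enoyl chloride (tigloyl chloride)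
Product: 18 (1S)-1-{(2S)-4-(acetoxymethyl)-2-[(2R,3R)-3-(3-{[tert-butyl(dimethyl)silyl]oxy}propyl)-3-methyloxiran-2-yl]-5-oxo-2,5-dihydrofuran-3-yl}-3-bromobut-3-en-1-yl (2E)-2-methylbut-2-enoate
Conditions: 17 (1.5 equiv), pyridine, DMAP (cat.), CH2Cl2, 0 °C → rt
Reagents that add atoms: none
Why: DMAP-catalysed O-acylation of the secondary alcohol with retention at C8; the E (tiglate) geometry is the stable one and the weak base leaves C6–H alone.

**Step 9**
Reactants: 18 (1S)-1-{(2S)-4-(acetoxymethyl)-2-[(2R,3R)-3-(3-{[tert-butyl(dimethyl)silyl]oxy}propyl)-3-methyloxiran-2-yl]-5-oxo-2,5-dihydrofuran-3-yl}-3-bromobut-3-en-1-yl (2E)-2-methylbut-2-enoate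
Product: 19 (1S)-1-{(2S)-4-(acetoxymethyl)-2-[(2R,3R)-3-(3-hydroxypropyl)-3-methyloxiran-2-yl]-5-oxo-2,5-dihydrofuran-3-yl}-3-bromobut-3-en-1-yl (2E)-2-methylbut-2-enoate
Conditions: HF·pyridine, pyridine, THF, 0 °C
Reagents that add atoms: none
Why: Buffered fluoride desilylation of the primary TBS ether, conditions under which the epoxide, the three esters and the alkenyl bromide are stable.

**Step 10**
Reactants: 19 (1S)-1-{(2S)-4-(acetoxymethyl)-2-[(2R,3R)-3-(3-hydroxypropyl)-3-methyloxiran-2-yl]-5-oxo-2,5-dihydrofuran-3-yl}-3-bromobut-3-en-1-yl (2E)-2-methylbut-2-enoate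
Product: 20 (1S)-1-{(2S)-4-(acetoxymethyl)-2-[(2R,3R)-3-methyl-3-(3-oxopropyl)oxiran-2-yl]-5-oxo-2,5-dihydrofuran-3-yl}-3-bromobut-3-en-1-yl (2E)-2-methylbut-2-enoate
Conditions: Dess–Martin periodinane, NaHCO3, CH2Cl2, rt
Reagents that add atoms: none
Why: Dess–Martin oxidation of the only free alcohol to the C1 aldehyde under buffered, non-basic conditions.

**Step 11**
Reactants: 20 (1S)-1-{(2S)-4-(acetoxymethyl)-2-[(2R,3R)-3-methyl-3-(3-oxopropyl)oxiran-2-yl]-5-oxo-2,5-dihydrofuran-3-yl}-3-bromobut-3-en-1-yl (2E)-2-methylbut-2-enoate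
Product: 21 (4R,5R,6S,8S)-13-acetoxy-4,5-epoxy-8-[(2E)-2-methylbut-2-enoyloxy]-1-oxogermacra-7(11),10(14)-dien-12,6-olide (CNP0225286.1)
Conditions: [Ir(dF(CF3)ppy)2(dtbbpy)]PF6 (2 mol %), NiBr2·dme (25 mol %), dtbbpy (25 mol %), quinuclidine (30 mol %), K2CO3, 1,4-dioxane (2 mM, slow addition of 20), blue LEDs, rt
Reagents that add atoms: none
Why: Proposed new method: the photo-oxidised quinuclidine radical cation abstracts the hydridic formyl hydrogen of the unhindered aliphatic C1 aldehyde (the α-acyloxy C–H bonds are polarity-mismatched), the nucleophilic acyl radical is captured by the alkenylnickel bromide formed by oxidative addition of zerovalent nickel into the C10–Br bond, and reductive elimination from trivalent nickel closes the ten-membered ring as the α-methylene ketone with no stereocentre formed; the closest known reaction type is the intermolecular aldehyde C–H arylation/alkenylation by nickel/photoredox/hydrogen-atom-transfer triple catalysis, here run intramolecularly at high dilution.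

**Compound list**
1 | tert-butyl(dimethyl)(pent-4-yn-1-yloxy)silane | C#CCCCO[Si](C)(C)C(C)(C)C | starting material
2 | [(1E)-5-{[tert-butyl(dimethyl)silyl]oxy}-2-methylpent-1-en-1-yl]dimethylalane | C[Al](C)/C=C(\C)CCCO[Si](C)(C)C(C)(C)C | intermediate
3 | (2E)-6-{[tert-butyl(dimethyl)silyl]oxy}-3-methylhex-2-en-1-ol | OC/C=C(\C)CCCO[Si](C)(C)C(C)(C)C | intermediate
4 | (2E)-6-{[tert-butyl(dimethyl)silyl]oxy}-3-methylhex-2-enal | O=C/C=C(\C)CCCO[Si](C)(C)C(C)(C)C | intermediate
5 | methyl propiolate | COC(=O)C#C | starting material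
6 | methyl(3-methoxy-3-oxoprop-1-yn-1-yl)zinc | COC(=O)C#C[Zn]C | intermediate
7 | methyl (4R,5E)-9-{[tert-butyl(dimethyl)silyl]oxy}-4-hydroxy-6-methylnon-5-en-2-ynoate | COC(=O)C#C[C@H](O)/C=C(\C)CCCO[Si](C)(C)C(C)(C)C | intermediate
8 | methyl (4S)-4-hydroxy-4-[(2R,3R)-3-(3-{[tert-butyl(dimethyl)silyl]oxy}propyl)-3-methyloxiran-2-yl]but-2-ynoate | COC(=O)C#C[C@H](O)[C@H]1O[C@]1(C)CCCO[Si](C)(C)C(C)(C)C | intermediate
9 | bromomagnesium alkenyl(vinyl)cuprate of 8 (vinyl on C7, copper on C11, syn; C6 alkoxide as O–MgBr) | C=C/C([C@H](O[Mg]Br)[C@H]1O[C@]1(C)CCCO[Si](C)(C)C(C)(C)C)=C(\[Cu-]C=C)C(=O)OC.[Mg+]Br | intermediate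
10 | methyl (2Z)-3-[(S)-hydroxy{(2R,3R)-3-(3-{[tert-butyl(dimethyl)silyl]oxy}propyl)-3-methyloxiran-2-yl}methyl]-2-(hydroxymethyl)penta-2,4-dienoate | C=C/C([C@H](O)[C@H]1O[C@]1(C)CCCO[Si](C)(C)C(C)(C)C)=C(\CO)C(=O)OC | intermediate
11 | (5S)-5-[(2R,3R)-3-(3-{[tert-butyl(dimethyl)silyl]oxy}propyl)-3-methyloxiran-2-yl]-4-ethenyl-3-(hydroxymethyl)furan-2(5H)-one | C=CC1=C(CO)C(=O)O[C@@H]1[C@H]1O[C@]1(C)CCCO[Si](C)(C)C(C)(C)C | intermediate
12 | {(5S)-5-[(2R,3R)-3-(3-{[tert-butyl(dimethyl)silyl]oxy}propyl)-3-methyloxiran-2-yl]-4-ethenyl-2-oxo-2,5-dihydrofuran-3-yl}methyl acetate | C=CC1=C(COC(C)=O)C(=O)O[C@@H]1[C@H]1O[C@]1(C)CCCO[Si](C)(C)C(C)(C)C | intermediate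
13 | secondary ozonide (1,2,4-trioxolan-3-yl in place of the ethenyl group of 12; mixture at the ozonide carbon) | C1OOC(O1)C1=C(COC(C)=O)C(=O)O[C@@H]1[C@H]1O[C@]1(C)CCCO[Si](C)(C)C(C)(C)C | intermediate
14 | {(5S)-5-[(2R,3R)-3-(3-{[tert-butyl(dimethyl)silyl]oxy}propyl)-3-methyloxiran-2-yl]-4-formyl-2-oxo-2,5-dihydrofuran-3-yl}methyl acetate | O=CC1=C(COC(C)=O)C(=O)O[C@@H]1[C@H]1O[C@]1(C)CCCO[Si](C)(C)C(C)(C)C | intermediate
15 | 2,3-dibromopropene | C=C(Br)CBr | starting material
16 | {(5S)-4-[(1S)-3-bromo-1-hydroxybut-3-en-1-yl]-5-[(2R,3R)-3-(3-{[tert-butyl(dimethyl)silyl]oxy}propyl)-3-methyloxiran-2-yl]-2-oxo-2,5-dihydrofuran-3-yl}methyl acetate | C=C(Br)C[C@H](O)C1=C(COC(C)=O)C(=O)O[C@@H]1[C@H]1O[C@]1(C)CCCO[Si](C)(C)C(C)(C)C | intermediate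
17 | (2E)-2-methylbut-2-enoyl chloride (tigloyl chloride) | C/C=C(\C)C(Cl)=O | starting material
18 | (1S)-1-{(2S)-4-(acetoxymethyl)-2-[(2R,3R)-3-(3-{[tert-butyl(dimethyl)silyl]oxy}propyl)-3-methyloxiran-2-yl]-5-oxo-2,5-dihydrofuran-3-yl}-3-bromobut-3-en-1-yl (2E)-2-methylbut-2-enoate | C=C(Br)C[C@H](OC(=O)/C(C)=C/C)C1=C(COC(C)=O)C(=O)O[C@@H]1[C@H]1O[C@]1(C)CCCO[Si](C)(C)C(C)(C)C | intermediate
19 | (1S)-1-{(2S)-4-(acetoxymethyl)-2-[(2R,3R)-3-(3-hydroxypropyl)-3-methyloxiran-2-yl]-5-oxo-2,5-dihydrofuran-3-yl}-3-bromobut-3-en-1-yl (2E)-2-methylbut-2-enoate | C=C(Br)C[C@H](OC(=O)/C(C)=C/C)C1=C(COC(C)=O)C(=O)O[C@@H]1[C@H]1O[C@]1(C)CCCO | intermediate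
20 | (1S)-1-{(2S)-4-(acetoxymethyl)-2-[(2R,3R)-3-methyl-3-(3-oxopropyl)oxiran-2-yl]-5-oxo-2,5-dihydrofuran-3-yl}-3-bromobut-3-en-1-yl (2E)-2-methylbut-2-enoate | C=C(Br)C[C@H](OC(=O)/C(C)=C/C)C1=C(COC(C)=O)C(=O)O[C@@H]1[C@H]1O[C@]1(C)CCC=O | intermediate
21 | (4R,5R,6S,8S)-13-acetoxy-4,5-epoxy-8-[(2E)-2-methylbut-2-enoyloxy]-1-oxogermacra-7(11),10(14)-dien-12,6-olide (CNP0225286.1) | C=C1C[C@H](OC(=O)/C(C)=C/C)C2=C(COC(C)=O)C(=O)O[C@@H]2[C@H]2O[C@]2(C)CCC1=O | target

**Totals**
Total step count: 11. Longest linear sequence: 11 (fully linear from 1; compounds 5, 15 and 17 are bought).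

**Three steps most likely to fail, each with a fallback**

Step 11 (ring closure). The acyl radical has to find the alkenylnickel of its own molecule. Oligomers, acyl-radical addition to the product enone, or stray hydrogen abstraction could win. Fallback: setting out from 20, close the same C1–C10 bond by a two-electron Nozaki–Hiyama–Kishi reaction (CrCl2 in excess, NiCl2 catalytic, DMSO/THF, high dilution). This gives the ten-membered C1 allylic alcohol (both C1 epimers) F1. Oxidation of the carbinol with Dess–Martin periodinane then brings the route back at 21.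

Step 5 (one-pot butenolide). The formaldehyde may enter from the wrong side of the allenoate, which gives an E ester that cannot lactonise, and the primary alkoxide must survive until the acid quench. Fallback: setting out from 8, run the same vinylcuprate addition but quench the α-cuprio enoate at −78 °C with I2, which reacts with retention. Acidic work-up and lactonisation give the 3-iodo-4-ethenyl butenolide F2. The CH2OH group is then installed by Stille coupling with Bu3SnCH2OH under Pd(PPh3)4 in dioxane. This comes back to the route at 11, which is acetylated as in the last stage of step 5 to give 12.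

Step 7 (C8 stereocentre). The β-formyl butenolide is Lewis-acid- and base-sensitive and the chromium catalyst may give poor facial control or reduce the aldehyde. Fallback: setting out from 14, do an unselective but very mild indium-mediated Barbier reaction with 15 (In powder, THF/H2O). This gives the C8-epimeric bromoallyl carbinols F3. Dess–Martin oxidation gives the C8 ketone F4. Reduction with (R)-2-methyl-CBS-oxazaborolidine and catecholborane (butenolide as the large group) then sets 8S by reagent control and comes back to the route at 16.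

**Further compounds**
F1 | step 11 | (4R,5R,6S,8S)-13-acetoxy-4,5-epoxy-1-hydroxy-8-[(2E)-2-methylbut-2-enoyloxy]germacra-7(11),10(14)-dien-12,6-olide (C1 epimers) | C=C1C[C@H](OC(=O)/C(C)=C/C)C2=C(COC(C)=O)C(=O)O[C@@H]2[C@H]2O[C@]2(C)CCC1O
F2 | step 5 | (5S)-5-[(2R,3R)-3-(3-{[tert-butyl(dimethyl)silyl]oxy}propyl)-3-methyloxiran-2-yl]-4-ethenyl-3-iodofuran-2(5H)-one | C=CC1=C(I)C(=O)O[C@@H]1[C@H]1O[C@]1(C)CCCO[Si](C)(C)C(C)(C)C
F3 | step 7 | {(5S)-4-(3-bromo-1-hydroxybut-3-en-1-yl)-5-[(2R,3R)-3-(3-{[tert-butyl(dimethyl)silyl]oxy}propyl)-3-methyloxiran-2-yl]-2-oxo-2,5-dihydrofuran-3-yl}methyl acetate (C8 epimers) | C=C(Br)CC(O)C1=C(COC(C)=O)C(=O)O[C@@H]1[C@H]1O[C@]1(C)CCCO[Si](C)(C)C(C)(C)C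
F4 | step 7 | {(5S)-4-(3-bromobut-3-enoyl)-5-[(2R,3R)-3-(3-{[tert-butyl(dimethyl)silyl]oxy}propyl)-3-methyloxiran-2-yl]-2-oxo-2,5-dihydrofuran-3-yl}methyl acetate | C=C(Br)CC(=O)C1=C(COC(C)=O)C(=O)O[C@@H]1[C@H]1O[C@]1(C)CCCO[Si](C)(C)C(C)(C)C
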